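**Plan**

- Feature used: ring B carries H at C6', OMe at C5' and C4', and OH at C3'. This run of atoms is the C4(H)–C3(OMe)=C2(OMe)–C1(=O) perimeter of a squarate-derived cyclobutenone, and C1'/C2' are the two carbons of a vinyl group held on chromone C2.
- Retrosynthesis: cut the C8 O–benzyl bond, then the C2'–C3' bond of ring B (ring expansion of a 4-alkenylcyclobutenone), then C1'–C6' (Stille coupling of a vinylstannane with a 4-chlorocyclobutenone), then O1–C2 and C2–C3 of the pyranone (Claisen condensation and cyclodehydration), and last the C4–C4a aryl–acyl bond.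
- Forward: ring A is bought and re-oxygenated by Baeyer–Villiger oxidation. Ring C closes in step 4 with the future C1'/C2' already attached as an acetyl group. The four-membered ring is joined in step 9 and becomes ring B in step 10. Hydrogenolysis ends the route.
- Stereochemistry (remark on the chemistry): the target has no stereocentre and no stereogenic double bond, so the requested single stereoisomer is the only one. The cyclobutenone intermediates are racemic at one sp3 carbon, which becomes aromatic C6'.

Key step: step 10

**Route**

Step 1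
Reactants: 1 2-hydroxy-3,4-dimethoxybenzaldehyde
Product: 2 2-(benzyloxy)-3,4-dimethoxybenzaldehyde
Conditions: BnBr, K2CO3, DMF, 60 °C
Reagents that add atoms: benzyl bromide, BrCc1ccccc1
Why: Williamson etherification of the only acidic site, the phenol, should proceed cleanly and leaves the aldehyde untouched.

Step 2
Reactants: 2 2-(benzyloxy)-3,4-dimethoxybenzaldehyde
Product: 4 2-(benzyloxy)-3,4-dimethoxyphenol, via aryl formate 3 (not isolated)
Conditions: mCPBA, CH2Cl2, 0 °C → rt; then K2CO3 (cat.), MeOH, rt
Reagents that add atoms: 3-chloroperoxybenzoic acid, OOC(=O)c1cccc(Cl)c1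
Why: In this Baeyer–Villiger (Dakin-type) oxidation the electron-rich aryl group, with ortho and para alkoxy donors, should migrate in preference to hydride, and the formate is methanolysed in the same flask.

Step 3
Reactants: 4 2-(benzyloxy)-3,4-dimethoxyphenol
Product: 5 1-[3-(benzyloxy)-2-hydroxy-4,5-dimethoxyphenyl]ethan-1-one
Conditions: AcOH, BF3·OEt2 (promoter), 60–70 °C; then aq NaOAc
Reagents that add atoms: acetic acid, CC(=O)O
Why: BF3-promoted Friedel–Crafts acylation of a free phenol (the in situ equivalent of a Fries rearrangement) should place the acetyl group at C6, the only open position ortho to the hydroxyl and also para to the C3 methoxy group, where the product is held as a boron chelate, and the moderate temperature is chosen to spare the benzyl ether.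

Step 4
Reactants: 5 1-[3-(benzyloxy)-2-hydroxy-4,5-dimethoxyphenyl]ethan-1-one; 6 ethyl 2,2-diethoxypropanoate
Product: 9 2-acetyl-8-(benzyloxy)-6,7-dimethoxy-4H-chromen-4-one, via β-diketone 7 (not isolated), via ketal chromone 8 (not isolated)
Conditions: NaH, THF, 0 °C → reflux; then AcOH, 2 M aq HCl, 70 °C
Reagents that add atoms: water, O
Why: Crossed Claisen condensation of the phenoxide-enolate dianion of 5 with the non-enolisable, alkoxy-activated ester 6 gives the β-diketone, which under aqueous acid should cyclodehydrate to the chromone (phenol oxygen onto the C3 carbonyl, six-membered ring) and then lose the ketal, delivering the acetyl group without any organometallic addition to a chromone ester.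

Step 5
Reactants: 9 2-acetyl-8-(benzyloxy)-6,7-dimethoxy-4H-chromen-4-one
Product: 10 1-[8-(benzyloxy)-6,7-dimethoxy-4-oxo-4H-chromen-2-yl]ethenyl trifluoromethanesulfonate
Conditions: KHMDS, THF, −78 °C; then PhNTf2, −78 → 0 °C; aq NH4Cl
Reagents that add atoms: N-phenyl-bis(trifluoromethanesulfonimide), O=S(=O)(N(c1ccccc1)S(=O)(=O)C(F)(F)F)C(F)(F)F
Why: Enol triflate formation should succeed because the acetyl methyl group holds the only acidic C–H bonds, so kinetic deprotonation by the hindered amide base at low temperature and O-sulfonylation of the enolate outrun conjugate attack on the chromone.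

Step 6
Reactants: 10 1-[8-(benzyloxy)-6,7-dimethoxy-4-oxo-4H-chromen-2-yl]ethenyl trifluoromethanesulfonate
Product: 11 8-(benzyloxy)-6,7-dimethoxy-2-[1-(trimethylstannyl)ethenyl]-4H-chromen-4-one
Conditions: Me3SnSnMe3 (excess), Pd(PPh3)4 (cat.), LiCl, THF, 60 °C
Reagents that add atoms: hexamethylditin, C[Sn](C)(C)[Sn](C)(C)C
Why: Palladium-catalysed stannylation of an enol triflate with a distannane (Stille-type, chloride-assisted) is a standard route to 1-substituted vinylstannanes, and excess distannane should suppress coupling of the product with unreacted triflate.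

Step 7
Reactants: 12 dimethyl squarate (3,4-dimethoxycyclobut-3-ene-1,2-dione)
Product: 13 4-hydroxy-2,3-dimethoxycyclobut-2-en-1-one (racemic)
Conditions: LiAlH(Ot-Bu)3, THF, −78 → −20 °C; aq Rochelle salt
Reagents that add atoms: none
Why: The bulky alkoxyaluminium hydride should add once to one of the two equivalent squarate carbonyls (1,2-reduction), since the resulting vinylogous ester is too electron-rich to be reduced further, and the new stereocentre is formed as a racemate that is later erased.

Step 8
Reactants: 13 4-hydroxy-2,3-dimethoxycyclobut-2-en-1-one (racemic)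
Product: 14 4-chloro-2,3-dimethoxycyclobut-2-en-1-one (racemic)
Conditions: PPh3, CCl4, CH2Cl2, 0 °C → rt; cold filtration, used at once
Reagents that add atoms: carbon tetrachloride, ClC(Cl)(Cl)Cl
Why: Appel chlorination converts the secondary allylic alcohol to the chloride under neutral conditions, which should avoid the acid-induced loss of an enol-ether methyl group, and the conjugated 4-chloro isomer is the thermodynamically preferred allylic chloride.

Step 9
Reactants: 11 8-(benzyloxy)-6,7-dimethoxy-2-[1-(trimethylstannyl)ethenyl]-4H-chromen-4-one; 14 4-chloro-2,3-dimethoxycyclobut-2-en-1-one (racemic)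
Product: 15 4-{1-[8-(benzyloxy)-6,7-dimethoxy-4-oxo-4H-chromen-2-yl]ethenyl}-2,3-dimethoxycyclobut-2-en-1-one (racemic)
Conditions: PdCl2(PhCN)2 (cat.), tri(2-furyl)phosphine (cat.), CuI (cat.), dioxane, rt, dark
Reagents that add atoms: none
Why: Stille coupling of a 4-chlorocyclobutenone should proceed by oxidative addition into the activated allylic C–Cl bond, copper-assisted transmetalation of the vinyl group and reductive elimination at C4 (which keeps the vinylogous ester conjugated), and ambient temperature is chosen to stay below the onset of electrocyclic ring opening so that 15 can be isolated.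

Step 10
Reactants: 15 4-{1-[8-(benzyloxy)-6,7-dimethoxy-4-oxo-4H-chromen-2-yl]ethenyl}-2,3-dimethoxycyclobut-2-en-1-one (racemic)
Product: 18 8-(benzyloxy)-2-(3-hydroxy-4,5-dimethoxyphenyl)-6,7-dimethoxy-4H-chromen-4-one, via dienylketene 16 (not isolated), via cyclohexadienone 17 (not isolated)
Conditions: toluene (0.02 M, degassed), 100 °C
Reagents that add atoms: none
Why: Heating should open the cyclobutenone by thermal conrotatory 4π electrocyclic cleavage of the C1–C4 bond to the vinylketene 16, whose ketene, enol-ether alkene and 1,1-disubstituted vinyl group form a 1,3,5-triene that closes by disrotatory 6π electrocyclisation (ketene carbon onto the vinyl CH2, new C2'–C3' bond) to cyclohexadienone 17, and enolisation then aromatises ring B. The closest known reaction type is the thermal ring expansion of 4-alkenylcyclobut-2-enones to phenols, the second half of the vinylketene–alkyne benzannulation. Ring B thus closes as a six-membered carbocycle by 6π electrocyclisation, the former carbonyl carbon becoming C3'–OH, the two methoxy-bearing squarate carbons C4' and C5', and the former sp3 carbon C6'–H. No stereocentre is created, since the racemic sp3 carbon of 15 and the CH2 of 17 both end as aromatic CH. The selectivity needed is torquoselectivity and site of closure: only the ketene with the alkenyl group rotated inward (cis to the ketene carbon) can cyclise, and because ring opening is reversible in a non-nucleophilic solvent the outward rotamer returns to 15 until all material has passed through the productive isomer, while the vinyl CH2 is the only triene terminus within reach and the chromone C2=C3 bond lies one atom too far to compete. High dilution and exclusion of nucleophiles should keep the ketene from dimerising or being trapped by the product phenol.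

Step 11
Reactants: 18 8-(benzyloxy)-2-(3-hydroxy-4,5-dimethoxyphenyl)-6,7-dimethoxy-4H-chromen-4-one
Product: 19 8-hydroxy-2-(3-hydroxy-4,5-dimethoxyphenyl)-6,7-dimethoxy-4H-chromen-4-one
Conditions: H2 (1 atm), 10% Pd/C, EtOAc–MeOH, rt
Reagents that add atoms: none
Why: Catalytic hydrogenolysis should cleave the benzyl aryl ether selectively, since the methyl ethers are inert and the conjugated chromone C2=C3 bond is not reduced at atmospheric pressure and room temperature.

**Compound list**

1 | 2-hydroxy-3,4-dimethoxybenzaldehyde | COc1ccc(C=O)c(O)c1OC | starting material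
2 | 2-(benzyloxy)-3,4-dimethoxybenzaldehyde | COc1ccc(C=O)c(OCc2ccccc2)c1OC | intermediate
3 | 2-(benzyloxy)-3,4-dimethoxyphenyl formate | COc1ccc(OC=O)c(OCc2ccccc2)c1OC | intermediate (not isolated)
4 | 2-(benzyloxy)-3,4-dimethoxyphenol | COc1ccc(O)c(OCc2ccccc2)c1OC | intermediate
5 | 1-[3-(benzyloxy)-2-hydroxy-4,5-dimethoxyphenyl]ethan-1-one | CC(=O)c1cc(OC)c(OC)c(OCc2ccccc2)c1O | intermediate
6 | ethyl 2,2-diethoxypropanoate | CCOC(=O)C(C)(OCC)OCC | starting material
7 | 1-[3-(benzyloxy)-2-hydroxy-4,5-dimethoxyphenyl]-4,4-diethoxypentane-1,3-dione | CCOC(C)(OCC)C(=O)CC(=O)c1cc(OC)c(OC)c(OCc2ccccc2)c1O | intermediate (not isolated)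
8 | 8-(benzyloxy)-2-(1,1-diethoxyethyl)-6,7-dimethoxy-4H-chromen-4-one | CCOC(C)(OCC)c1cc(=O)c2cc(OC)c(OC)c(OCc3ccccc3)c2o1 | intermediate (not isolated)
9 | 2-acetyl-8-(benzyloxy)-6,7-dimethoxy-4H-chromen-4-one | CC(=O)c1cc(=O)c2cc(OC)c(OC)c(OCc3ccccc3)c2o1 | intermediate
10 | 1-[8-(benzyloxy)-6,7-dimethoxy-4-oxo-4H-chromen-2-yl]ethenyl trifluoromethanesulfonate | C=C(OS(=O)(=O)C(F)(F)F)c1cc(=O)c2cc(OC)c(OC)c(OCc3ccccc3)c2o1 | intermediate
11 | 8-(benzyloxy)-6,7-dimethoxy-2-[1-(trimethylstannyl)ethenyl]-4H-chromen-4-one | C=C([Sn](C)(C)C)c1cc(=O)c2cc(OC)c(OC)c(OCc3ccccc3)c2o1 | intermediate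
12 | dimethyl squarate (3,4-dimethoxycyclobut-3-ene-1,2-dione) | COC1=C(OC)C(=O)C1=O | starting material
13 | 4-hydroxy-2,3-dimethoxycyclobut-2-en-1-one (racemic) | COC1=C(OC)C(=O)C1O | intermediate
14 | 4-chloro-2,3-dimethoxycyclobut-2-en-1-one (racemic) | COC1=C(OC)C(=O)C1Cl | intermediate
15 | 4-{1-[8-(benzyloxy)-6,7-dimethoxy-4-oxo-4H-chromen-2-yl]ethenyl}-2,3-dimethoxycyclobut-2-en-1-one (racemic) | COC1=C(OC)C(=O)C1C(=C)c1cc(=O)c2cc(OC)c(OC)c(OCc3ccccc3)c2o1 | intermediate
16 | 5-[8-(benzyloxy)-6,7-dimethoxy-4-oxo-4H-chromen-2-yl]-2,3-dimethoxyhexa-1,3,5-trien-1-one (ketene; alkenyl group cis to the ketene carbon across C3=C4) | COC(=C=O)/C(OC)=C\C(=C)c1cc(=O)c2cc(OC)c(OC)c(OCc3ccccc3)c2o1 | intermediate (not isolated)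
17 | 5-[8-(benzyloxy)-6,7-dimethoxy-4-oxo-4H-chromen-2-yl]-2,3-dimethoxycyclohexa-2,4-dien-1-one | COC1=C(OC)C=C(CC1=O)c1cc(=O)c2cc(OC)c(OC)c(OCc3ccccc3)c2o1 | intermediate (not isolated)
18 | 8-(benzyloxy)-2-(3-hydroxy-4,5-dimethoxyphenyl)-6,7-dimethoxy-4H-chromen-4-one | COc1cc(-c2cc(=O)c3cc(OC)c(OC)c(OCc4ccccc4)c3o2)cc(O)c1OC | intermediate
19 | 8-hydroxy-2-(3-hydroxy-4,5-dimethoxyphenyl)-6,7-dimethoxy-4H-chromen-4-one | COc1cc(-c2cc(=O)c3cc(OC)c(OC)c(O)c3o2)cc(O)c1OC | target

**Summary**

Total step count: 11. Longest linear sequence: 9 steps (steps 1–6, then 9, 10 and 11). The squarate branch (steps 7 and 8) joins at step 9.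

Steps most likely to fail:

1. Step 9. Transmetalation from the α-branched, electron-poor vinylstannane may be slow, so that protodestannylation, methyl transfer from tin and decay of the sensitive chloride outcompete C–C bond formation, and a long reaction may let the coupled product begin to ring-open. The fallback sets out from 11 and returns at 15. Iododestannylation of 11 (I2, CH2Cl2, 0 °C) should give 8-(benzyloxy)-2-(1-iodoethenyl)-6,7-dimethoxy-4H-chromen-4-one F1. Zinc insertion (Zn dust, LiCl, THF, rt) should convert it into {1-[8-(benzyloxy)-6,7-dimethoxy-4-oxo-4H-chromen-2-yl]ethenyl}zinc iodide F2, an organometallic that tolerates the chromone carbonyl. Palladium-catalysed Negishi coupling of F2 with chloride 14 (Pd2(dba)3, tri(2-furyl)phosphine, THF, 0 °C → rt) relies on the much faster transmetalation from zinc and should give 15.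

2. Step 8. The allylic C–Cl bond may ionise with help from the C2 methoxy group, followed by loss of a methyl group toward the cyclobutenedione, or chloride may be delivered with allylic transposition, during chlorination or concentration. The fallback sets out from 13 and returns at 15. Acetylation of 13 (Ac2O, pyridine, DMAP cat., CH2Cl2, 0 °C) should give 2,3-dimethoxy-4-oxocyclobut-2-en-1-yl acetate F3, an isolable ester. Coupling of F3 with stannane 11 under the conditions used for allylic acetates (Pd(dba)2, LiCl, DMF, rt to 40 °C) passes through the same oxocyclobutenyl-palladium intermediate and should give 15 without ever handling the chloride.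

3. Step 3. The benzyl group may be cleaved by the Lewis acid or transferred to the electron-rich ring at the temperature needed for acylation. The fallback sets out from 4 and returns at 5. Bromination of 4 with NBS (MeCN, 0 °C), directed by the free hydroxyl to its only open ortho position, should give 2-(benzyloxy)-6-bromo-3,4-dimethoxyphenol F4. Stille coupling with tributyl(1-ethoxyvinyl)stannane (Pd(PPh3)4, dioxane, 100 °C) should give 2-(benzyloxy)-6-(1-ethoxyethenyl)-3,4-dimethoxyphenol F5, and mild hydrolysis (1 M HCl, THF, rt) of this enol ether should give 5 with no Lewis acid present at any stage.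

**Further compounds**

F1 | step 9 | 8-(benzyloxy)-2-(1-iodoethenyl)-6,7-dimethoxy-4H-chromen-4-one | C=C(I)c1cc(=O)c2cc(OC)c(OC)c(OCc3ccccc3)c2o1
F2 | step 9 | {1-[8-(benzyloxy)-6,7-dimethoxy-4-oxo-4H-chromen-2-yl]ethenyl}zinc iodide | C=C([Zn]I)c1cc(=O)c2cc(OC)c(OC)c(OCc3ccccc3)c2o1
F3 | step 8 | 2,3-dimethoxy-4-oxocyclobut-2-en-1-yl acetate (racemic) | CC(=O)OC1C(OC)=C(OC)C1=O
F4 | step 3 | 2-(benzyloxy)-6-bromo-3,4-dimethoxyphenol | COc1cc(Br)c(O)c(OCc2ccccc2)c1OC
F5 | step 3 | 2-(benzyloxy)-6-(1-ethoxyethenyl)-3,4-dimethoxyphenol | CCOC(=C)c1cc(OC)c(OC)c(OCc2ccccc2)c1O
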